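**Plan**

- Labels: ring A = C1 (methyl-bearing alkene carbon), C2, C3, C4, C5 (quaternary), C6; C7 = enol-ester CH. Ring B = seven-membered enol lactone, ring C = benzene, ring D = quinone, ring E = thiazine dioxide.
- Retrosynthetic cuts, in order: the C–S and C–N bonds of ring E (hypotaurine onto the quinone); the quinone oxygens (back to a 5,8-dimethoxynaphthalene); the lactone C7O–C(=O) bond of ring B; the C1=C2 alkene (back to a C2 ketone); the C6–C7 and C1–CH3 bonds together; last the aryl–C5 bond.
- Forward: rings C/D come from 2,3-dibromonaphthalene and ring A from 4-methylanisole. They are joined at C5 by palladium γ-arylation, and ring A is dehydrogenated to the dienone. The copper step then adds C7 and the C1 methyl, C2 is deoxygenated to leave C1=C2, ring B closes by enol lactonisation, ring D is unmasked and ring E is annulated last.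
- Enabling feature: while C2 is a carbonyl, the arms C6=C1 and C4=C3 leaving C5 are mirror images. The dienone is therefore achiral, and the crowded C5 needs no asymmetric bond formation of its own.
- Stereochemistry: C5, the only stereocentre of the target (S), is fixed when the chiral copper catalyst picks one arm. The C6 and C1 centres made alongside become sp2 later.

Key step: step 8

Remark: the sense of induction of the copper–ferrocenyl diphosphine catalyst on dienone 11 is assumed by analogy with simpler cyclic enones; the ligand antipode is to be chosen so that 16 has the (1R,5R,6R) configuration drawn.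

**Route**

Step 1
Reactants: 1 2,3-dibromonaphthalene
Product: 2 6,7-dibromonaphthalene-1,4-dione
Conditions: CrO3, AcOH/H2O, 25 → 60 °C
Reagents that add atoms: chromium trioxide, O=[Cr](=O)=O
Why: Chromic acid oxidation of a naphthalene to the 1,4-naphthoquinone attacks the alpha positions of the more electron-rich ring, here the ring without bromine, so the symmetrical dibromoquinone should form.

Step 2
Reactants: 2 6,7-dibromonaphthalene-1,4-dione
Product: 4 2,3-dibromo-5,8-dimethoxynaphthalene, via 6,7-dibromonaphthalene-1,4-diol 3 (not isolated)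
Conditions: Na2S2O4, Bu4NBr, THF/H2O, 25 °C; then KOH, Me2SO4, 25 °C, under N2
Reagents that add atoms: dimethyl sulfate, COS(=O)(=O)OC
Why: Dithionite reduction followed by phase-transfer Williamson O-methylation is the standard reductive methylation of a quinone, and the aryl bromides are inert to it.

Step 3
Reactants: 4 2,3-dibromo-5,8-dimethoxynaphthalene
Product: 6 tert-butyl 3-bromo-5,8-dimethoxy-2-naphthoate, via (3-bromo-5,8-dimethoxynaphthalen-2-yl)magnesium chloride 5 (not isolated)
Conditions: iPrMgCl·LiCl (1.05 equiv), THF, –15 °C; then Boc2O, –15 → 0 °C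
Reagents that add atoms: di-tert-butyl dicarbonate, CC(C)(C)OC(=O)OC(=O)OC(C)(C)C
Why: Bromine–magnesium exchange on the symmetrical ortho-dibromide can only give one mono-Grignard reagent, which is stable below 0 °C (no aryne formation) and is acylated by Boc2O to the tert-butyl ester, so the 2,3-pattern is set without a regiochemical question.

Step 4
Reactants: 7 4-methylanisole
Product: 9 4-methylcyclohex-3-en-1-one, via 1-methoxy-4-methylcyclohexa-1,4-diene 8 (not isolated)
Conditions: Li, NH3 (l), t-BuOH, THF, –78 → –33 °C; then (CO2H)2, MeOH/H2O, 25 °C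
Reagents that add atoms: water, O
Why: Birch reduction leaves the methoxy- and methyl-substituted double bonds, and mild oxalic acid hydrolysis of the enol ether releases the β,γ-unsaturated ketone without moving the alkene into conjugation.

Step 5
Reactants: 6 tert-butyl 3-bromo-5,8-dimethoxy-2-naphthoate; 9 4-methylcyclohex-3-en-1-one
Product: 10 tert-butyl 5,8-dimethoxy-3-(1-methyl-4-oxocyclohex-2-en-1-yl)-2-naphthoate (racemic)
Conditions: Pd2(dba)3 (2.5 mol %), XPhos (10 mol %), Cs2CO3, toluene, 80 °C
Reagents that add atoms: none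
Why: In this palladium-catalysed γ-arylation of a β,γ-unsaturated ketone, carbonate forms the extended dienolate and reductive elimination at its methyl-bearing γ terminus gives the conjugated enone with the aryl-bearing quaternary carbon; the new centre is racemic and is erased in step 6.

Step 6
Reactants: 10 tert-butyl 5,8-dimethoxy-3-(1-methyl-4-oxocyclohex-2-en-1-yl)-2-naphthoate
Product: 11 tert-butyl 5,8-dimethoxy-3-(1-methyl-4-oxocyclohexa-2,5-dien-1-yl)-2-naphthoate
Conditions: IBX (2.5 equiv), DMSO, 75 °C
Reagents that add atoms: none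
Why: IBX dehydrogenation of the saturated α,β-positions of the ketone installs the second enone alkene, the quaternary carbon blocks aromatisation, and the product is achiral (mirror plane through C2, C5, methyl and aryl).

Step 7
Reactants: 12 (chloromethyl)(isopropoxy)dimethylsilane
Product: 13 (isopropoxydimethylsilyl)methylmagnesium chloride (titrated Et2O solution)
Conditions: Mg turnings, BrCH2CH2Br (cat.), Et2O, reflux
Reagents that add atoms: magnesium, [Mg]
Why: Direct magnesium insertion into the primary chloride gives the Grignard reagent, prepared in diethyl ether because copper–diphosphine conjugate additions are run in weakly coordinating ethers.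

Step 8
Reactants: 11 tert-butyl 5,8-dimethoxy-3-(1-methyl-4-oxocyclohexa-2,5-dien-1-yl)-2-naphthoate; 13 (isopropoxydimethylsilyl)methylmagnesium chloride; 14 iodomethane
Product: 16 tert-butyl 3-[(1R,5R,6R)-6-{[dimethyl(propan-2-yloxy)silyl]methyl}-1,5-dimethyl-4-oxocyclohex-2-en-1-yl]-5,8-dimethoxy-2-naphthoate (silylmethyl anti to the naphthyl group, C1 methyl trans to the silylmethyl group), via magnesium enolate 15 (not isolated)
Conditions: CuBr·SMe2 (5 mol %), (R)-1-[(S)-2-(diphenylphosphino)ferrocenyl]ethyldicyclohexylphosphine (6 mol %), 13 (1.2 equiv), t-BuOMe/CH2Cl2, –78 °C; then MeI (5 equiv), DMPU, –78 → 0 °C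
Reagents that add atoms: iodomethane (14), CI
Why: The monovalent copper–diphosphine complex is transmetalated by 13, binds the π face of one enone arm and adds at the β-carbon C6 to give a trivalent copper σ-complex whose reductive elimination forms C6–C7; the closest known reaction type is the copper-catalysed enantioselective conjugate addition of Grignard reagents to cyclic enones, as used to desymmetrise 4,4-disubstituted cyclohexadienones with enolate trapping. No ring is closed. The catalyst selects the face of the β-carbon while the ortho-substituted naphthyl group steers attack to the face anti to itself, so only one of the two enantiotopic arms meets both demands; this choice of arm fixes C5 (R in 16, S in the target where the CIP ranks change) and sets C6 in the same event. Enolate 15 is regiodefined at C1=C2, cannot take a second addition, and with DMPU is C-methylated by iodomethane trans to the neighbouring silylmethyl group (substrate control at C1). The step needs 1,4- over 1,2-addition (copper catalysis at –78 °C, hindered tert-butyl ester), mono-addition (the enolate) and arm selection (ligand antipode matched to the anti-to-aryl bias); the syn diastereomer, which carries the opposite C5 configuration, should be removed by chromatography of 16.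

Step 9
Reactants: 16 tert-butyl 3-[(1R,5R,6R)-6-{[dimethyl(propan-2-yloxy)silyl]methyl}-1,5-dimethyl-4-oxocyclohex-2-en-1-yl]-5,8-dimethoxy-2-naphthoate
Product: 17 tert-butyl 3-[(1R,6S)-6-{[dimethyl(propan-2-yloxy)silyl]methyl}-1,5-dimethyl-4-[(trifluoromethanesulfonyl)oxy]cyclohexa-2,4-dien-1-yl]-5,8-dimethoxy-2-naphthoate
Conditions: KN(SiMe3)2, THF, –78 °C; then PhNTf2, –78 → 0 °C
Reagents that add atoms: N-phenylbis(trifluoromethanesulfonimide), O=S(=O)(N(c1ccccc1)S(=O)(=O)C(F)(F)F)C(F)(F)F
Why: Enone 16 has a single enolisable position, C1, because the γ-carbon C5 is quaternary, so kinetic deprotonation and O-sulfonylation give the 2-triflyloxy-1,3-diene regiospecifically; the C1 centre is erased, C5 and C6 are untouched.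

Step 10
Reactants: 17 tert-butyl 3-[(1R,6S)-6-{[dimethyl(propan-2-yloxy)silyl]methyl}-1,5-dimethyl-4-[(trifluoromethanesulfonyl)oxy]cyclohexa-2,4-dien-1-yl]-5,8-dimethoxy-2-naphthoate
Product: 19 tert-butyl 3-[(1R,6R)-6-(hydroxymethyl)-1,5-dimethylcyclohexa-2,4-dien-1-yl]-5,8-dimethoxy-2-naphthoate, via silyl diene 18 (not isolated)
Conditions: Pd(OAc)2 (5 mol %), PPh3, Bu3N, HCO2H, DMF, 60 °C; then KF, KHCO3, 30% H2O2, THF/MeOH, 25 °C
Reagents that add atoms: hydrogen peroxide, OO
Why: Palladium-catalysed formate reduction replaces the enol triflate by hydrogen with the C1=C2 bond kept in place, and Tamao oxidation of the crude alkoxysilane turns C7–Si into C7–OH under mildly basic peroxide that leaves the diene and the tert-butyl ester alone.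

Step 11
Reactants: 19 tert-butyl 3-[(1R,6R)-6-(hydroxymethyl)-1,5-dimethylcyclohexa-2,4-dien-1-yl]-5,8-dimethoxy-2-naphthoate
Product: 20 tert-butyl 3-[(1R,2R)-2-(hydroxymethyl)-1,3-dimethylcyclohex-3-en-1-yl]-5,8-dimethoxy-2-naphthoate
Conditions: 2-nitrobenzenesulfonohydrazide, Et3N, CH2Cl2, 25 °C
Reagents that add atoms: none
Why: Diimide generated in situ transfers H2 in a concerted 1,2-fashion and reacts far faster with the cis-disubstituted C3=C4 bond of the conjugated diene than with the trisubstituted C1=C2 bond, so the methyl-bearing alkene should stay where it is.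

Step 12
Reactants: 20 tert-butyl 3-[(1R,2R)-2-(hydroxymethyl)-1,3-dimethylcyclohex-3-en-1-yl]-5,8-dimethoxy-2-naphthoate
Product: 21 tert-butyl 3-[(1R,2R)-2-formyl-1,3-dimethylcyclohex-3-en-1-yl]-5,8-dimethoxy-2-naphthoate
Conditions: Dess–Martin periodinane, pyridine, CH2Cl2, 0 °C
Reagents that add atoms: none
Why: Buffered Dess–Martin oxidation gives the β,γ-unsaturated aldehyde without enolising conditions, and any epimerisation at C6 is harmless because that centre is removed in step 13.

Step 13
Reactants: 21 tert-butyl 3-[(1R,2R)-2-formyl-1,3-dimethylcyclohex-3-en-1-yl]-5,8-dimethoxy-2-naphthoate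
Product: 23 (S)-dimethoxy enol lactone (ring B closed: naphthoyl C(=O)–O–C7H=C6, C1(CH3)=C2 in ring A, C5 bearing methyl and the naphthalene C3), via aldehyde acid 22 (not isolated)
Conditions: TsOH·H2O (20 mol %), toluene, 80 → 110 °C, Dean–Stark
Reagents that add atoms: none
Why: Acid-catalysed loss of isobutene frees the carboxylic acid, which adds to the aldehyde to give the seven-membered hydroxy lactone and is dehydrated toward C6 to the conjugated dienol ester (enol lactonisation of an aldehydo acid with azeotropic water removal); C6 becomes sp2 and C5 is not involved.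

Step 14
Reactants: 23 (S)-dimethoxy enol lactone
Product: 24 (S)-enol lactone naphthoquinone (ring D as the 1,4-quinone)
Conditions: (NH4)2Ce(NO3)6 (2.5 equiv), MeCN/H2O, 0 °C
Reagents that add atoms: water, O
Why: Oxidative demethylation of the 1,4-dimethoxyarene by tetravalent cerium gives the quinone quickly at 0 °C, before the much less electron-rich dienol ester can react.

Step 15
Reactants: 24 (S)-enol lactone naphthoquinone; 25 hypotaurine (2-aminoethanesulfinic acid)
Product: 26 CNP0348176.1
Conditions: hypotaurine (1.5 equiv), MeCN/EtOH/H2O, 25 → 40 °C, open to air, no added base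
Reagents that add atoms: hypotaurine (25), NCCS(=O)O
Why: In this known hypotaurine annulation of quinones the reagent reacts as its ammonium sulfinate, so sulfur is expected to add first at the quinone carbon β to the more electron-poor carbonyl (the one whose ring C carbon is para to the lactone carbonyl); after air reoxidation the amine closes the six-membered ring on the neighbouring carbon and a second oxidation gives the thiazine-dioxide-fused quinone.

**Compound list**

1 | 2,3-dibromonaphthalene | Brc1cc2ccccc2cc1Br | starting material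
2 | 6,7-dibromonaphthalene-1,4-dione | O=C1C=CC(=O)c2cc(Br)c(Br)cc12 | intermediate
3 | 6,7-dibromonaphthalene-1,4-diol | Oc1ccc(O)c2cc(Br)c(Br)cc12 | intermediate
4 | 2,3-dibromo-5,8-dimethoxynaphthalene | COc1ccc(OC)c2cc(Br)c(Br)cc12 | intermediate
5 | (3-bromo-5,8-dimethoxynaphthalen-2-yl)magnesium chloride | COc1ccc(OC)c2cc(Br)c([Mg]Cl)cc12 | intermediate
6 | tert-butyl 3-bromo-5,8-dimethoxy-2-naphthoate | COc1ccc(OC)c2cc(Br)c(cc12)C(=O)OC(C)(C)C | intermediate
7 | 4-methylanisole | COc1ccc(C)cc1 | starting material
8 | 1-methoxy-4-methylcyclohexa-1,4-diene | COC1=CCC(C)=CC1 | intermediate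
9 | 4-methylcyclohex-3-en-1-one | CC1=CCC(=O)CC1 | intermediate
10 | tert-butyl 5,8-dimethoxy-3-(1-methyl-4-oxocyclohex-2-en-1-yl)-2-naphthoate (racemic) | CC1(C=CC(=O)CC1)c1cc2c(OC)ccc(OC)c2cc1C(=O)OC(C)(C)C | intermediate
11 | tert-butyl 5,8-dimethoxy-3-(1-methyl-4-oxocyclohexa-2,5-dien-1-yl)-2-naphthoate (achiral) | CC1(C=CC(=O)C=C1)c1cc2c(OC)ccc(OC)c2cc1C(=O)OC(C)(C)C | intermediate
12 | (chloromethyl)(isopropoxy)dimethylsilane | CC(C)O[Si](C)(C)CCl | starting material
13 | (isopropoxydimethylsilyl)methylmagnesium chloride | CC(C)O[Si](C)(C)C[Mg]Cl | intermediate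
14 | iodomethane | CI | starting material
15 | chloromagnesium dienolate, tert-butyl 3-[(1R,6R)-4-(chloromagnesiooxy)-6-{[dimethyl(propan-2-yloxy)silyl]methyl}-1-methylcyclohexa-2,4-dien-1-yl]-5,8-dimethoxy-2-naphthoate | C1=C(O[Mg]Cl)C=C[C@](c2cc3c(OC)ccc(OC)c3cc2C(=O)OC(C)(C)C)(C)[C@@H]1C[Si](C)(C)OC(C)C | intermediate
16 | tert-butyl 3-[(1R,5R,6R)-6-{[dimethyl(propan-2-yloxy)silyl]methyl}-1,5-dimethyl-4-oxocyclohex-2-en-1-yl]-5,8-dimethoxy-2-naphthoate | C[C@H]1C(=O)C=C[C@](c2cc3c(OC)ccc(OC)c3cc2C(=O)OC(C)(C)C)(C)[C@@H]1C[Si](C)(C)OC(C)C | intermediate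
17 | tert-butyl 3-[(1R,6S)-6-{[dimethyl(propan-2-yloxy)silyl]methyl}-1,5-dimethyl-4-[(trifluoromethanesulfonyl)oxy]cyclohexa-2,4-dien-1-yl]-5,8-dimethoxy-2-naphthoate | CC1=C(OS(=O)(=O)C(F)(F)F)C=C[C@](c2cc3c(OC)ccc(OC)c3cc2C(=O)OC(C)(C)C)(C)[C@@H]1C[Si](C)(C)OC(C)C | intermediate
18 | tert-butyl 3-[(1R,6R)-6-{[dimethyl(propan-2-yloxy)silyl]methyl}-1,5-dimethylcyclohexa-2,4-dien-1-yl]-5,8-dimethoxy-2-naphthoate | CC1=CC=C[C@](c2cc3c(OC)ccc(OC)c3cc2C(=O)OC(C)(C)C)(C)[C@@H]1C[Si](C)(C)OC(C)C | intermediate
19 | tert-butyl 3-[(1R,6R)-6-(hydroxymethyl)-1,5-dimethylcyclohexa-2,4-dien-1-yl]-5,8-dimethoxy-2-naphthoate | CC1=CC=C[C@](c2cc3c(OC)ccc(OC)c3cc2C(=O)OC(C)(C)C)(C)[C@@H]1CO | intermediate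
20 | tert-butyl 3-[(1R,2R)-2-(hydroxymethyl)-1,3-dimethylcyclohex-3-en-1-yl]-5,8-dimethoxy-2-naphthoate | CC1=CCC[C@](c2cc3c(OC)ccc(OC)c3cc2C(=O)OC(C)(C)C)(C)[C@@H]1CO | intermediate
21 | tert-butyl 3-[(1R,2R)-2-formyl-1,3-dimethylcyclohex-3-en-1-yl]-5,8-dimethoxy-2-naphthoate | CC1=CCC[C@](c2cc3c(OC)ccc(OC)c3cc2C(=O)OC(C)(C)C)(C)[C@@H]1C=O | intermediate
22 | 3-[(1R,2R)-2-formyl-1,3-dimethylcyclohex-3-en-1-yl]-5,8-dimethoxy-2-naphthoic acid | CC1=CCC[C@](c2cc3c(OC)ccc(OC)c3cc2C(=O)O)(C)[C@@H]1C=O | intermediate
23 | (S)-dimethoxy enol lactone: 5,8-dimethoxynaphthalene whose C2 carbonyl is joined through oxygen to C7H, C7=C6 exocyclic to ring A, C1(CH3)=C2 in ring A, C5 (S) bearing methyl and the naphthalene C3 | CC1=CCC[C@]2(C)C1=COC(=O)c1cc3c(OC)ccc(OC)c3cc12 | intermediate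
24 | (S)-enol lactone naphthoquinone: 23 with the dimethoxy ring as the 1,4-quinone | CC1=CCC[C@]2(C)C1=COC(=O)c1cc3c(cc12)C(=O)C=CC3=O | intermediate
25 | hypotaurine (2-aminoethanesulfinic acid) | NCCS(=O)O | starting material
26 | CNP0348176.1: (S)-enol lactone quinone fused to a 1,1-dioxo-1,4-thiazine, NH on the quinone carbon next to the carbonyl whose ring C carbon is para to the lactone carbonyl, SO2 on the other | CC1=CCC[C@]2(C)C1=COC(=O)c1cc3c(cc12)C(=O)C1=C(C3=O)S(=O)(=O)CCN1 | target

**Step count**

Total: 15 steps. Longest linear sequence: 13 steps (from 1 through steps 1–3, 5, 6 and 8–15).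

**Steps most likely to fail**

Step 5. Reductive elimination at the γ-carbon may be slow because the arylpalladium carries an ortho ester and a quaternary centre is being made; α-arylation, reduction of 6 or self-condensation of 9 could then take over. The fallback sets out from 6 and rejoins at 10 by a Robinson annulation instead of a cross-coupling at the quaternary carbon. Suzuki coupling of 6 with isopropenylboronic acid pinacol ester (Pd(dppf)Cl2, K2CO3, dioxane/H2O) should give tert-butyl 5,8-dimethoxy-3-(prop-1-en-2-yl)-2-naphthoate F1. Hydroboration with 9-BBN gives tert-butyl 3-[1-(9-borabicyclo[3.3.1]nonan-9-yl)propan-2-yl]-5,8-dimethoxy-2-naphthoate F2, which NaBO3 oxidises to tert-butyl 3-(1-hydroxypropan-2-yl)-5,8-dimethoxy-2-naphthoate F3. Dess–Martin oxidation gives tert-butyl 5,8-dimethoxy-3-(1-oxopropan-2-yl)-2-naphthoate F4. With methyl vinyl ketone and catalytic KOH in EtOH at 0 °C, the Michael adduct tert-butyl 5,8-dimethoxy-3-(2-methyl-1,5-dioxohexan-2-yl)-2-naphthoate F5 forms and condenses to 10.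

Step 8. Arm selection may be poor if the catalyst's face preference is mismatched with, or overridden by, the substrate bias (for example ester-assisted delivery syn to the aryl group). The magnesium enolate may also alkylate slowly, so that proton exchange with product scrambles the enolate during the warm-up. The fallback sets out from 11 (with 13) and rejoins at 16, separating addition from alkylation. The same copper-catalysed addition run with Me3SiCl present should trap 15 as the trimethylsilyl dienol ether F6, which can be purified and freed of the syn diastereomer. t-BuOK in THF then releases the potassium enolate F7 regiospecifically (an alkoxide is used rather than MeLi so that the isopropoxysilane stays oxidisable), and 14 with DMPU gives 16.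

Step 15. Regiocontrol may be lost if nitrogen adds first or if both quinone carbons are attacked, giving the isomeric thiazine, and the free amine may open the enol lactone. The fallback sets out from 24 and rejoins at 26 with the order of bond formation enforced. Hypotaurine 25 is first protected (Boc2O, NaHCO3, H2O/dioxane) as sodium 2-[(tert-butoxycarbonyl)amino]ethane-1-sulfinate F8. Its sulfa-Michael addition to 24 should give the Boc-aminoethylsulfonyl hydroquinone F9, and Ag2O oxidises this to the sulfonylquinone F10. TFA in CH2Cl2 removes the Boc group to give the aminoethylsulfonyl quinone F11, which on neutralisation in air closes ring E on the adjacent carbon and is oxidised to 26.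

**Further compounds**

F1 | step 5 | tert-butyl 5,8-dimethoxy-3-(prop-1-en-2-yl)-2-naphthoate | CC(=C)c1cc2c(OC)ccc(OC)c2cc1C(=O)OC(C)(C)C
F2 | step 5 | tert-butyl 3-[1-(9-borabicyclo[3.3.1]nonan-9-yl)propan-2-yl]-5,8-dimethoxy-2-naphthoate (racemic) | CC(CB1C2CCCC1CCC2)c1cc2c(OC)ccc(OC)c2cc1C(=O)OC(C)(C)C
F3 | step 5 | tert-butyl 3-(1-hydroxypropan-2-yl)-5,8-dimethoxy-2-naphthoate (racemic) | CC(CO)c1cc2c(OC)ccc(OC)c2cc1C(=O)OC(C)(C)C
F4 | step 5 | tert-butyl 5,8-dimethoxy-3-(1-oxopropan-2-yl)-2-naphthoate (racemic) | CC(C=O)c1cc2c(OC)ccc(OC)c2cc1C(=O)OC(C)(C)C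
F5 | step 5 | tert-butyl 5,8-dimethoxy-3-(2-methyl-1,5-dioxohexan-2-yl)-2-naphthoate (racemic) | CC(=O)CCC(C)(C=O)c1cc2c(OC)ccc(OC)c2cc1C(=O)OC(C)(C)C
F6 | step 8 | tert-butyl 3-[(1R,6R)-6-{[dimethyl(propan-2-yloxy)silyl]methyl}-1-methyl-4-[(trimethylsilyl)oxy]cyclohexa-2,4-dien-1-yl]-5,8-dimethoxy-2-naphthoate | C1=C(O[Si](C)(C)C)C=C[C@](c2cc3c(OC)ccc(OC)c3cc2C(=O)OC(C)(C)C)(C)[C@@H]1C[Si](C)(C)OC(C)C
F7 | step 8 | potassium dienolate corresponding to F6 | C1=C(O[K])C=C[C@](c2cc3c(OC)ccc(OC)c3cc2C(=O)OC(C)(C)C)(C)[C@@H]1C[Si](C)(C)OC(C)C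
F8 | step 15 | sodium 2-[(tert-butoxycarbonyl)amino]ethane-1-sulfinate | CC(C)(C)OC(=O)NCCS(=O)[O-].[Na+]
F9 | step 15 | hydroquinone of 24 bearing the 2-(Boc-amino)ethylsulfonyl group on the ring D carbon that carries SO2 in 26 | CC1=CCC[C@]2(C)C1=COC(=O)c1cc3c(cc12)c(O)cc(S(=O)(=O)CCNC(=O)OC(C)(C)C)c3O
F10 | step 15 | sulfonylquinone obtained by oxidation of F9 | CC1=CCC[C@]2(C)C1=COC(=O)c1cc3c(cc12)C(=O)C=C(S(=O)(=O)CCNC(=O)OC(C)(C)C)C3=O
F11 | step 15 | 2-aminoethylsulfonyl quinone (free amine of F10) | CC1=CCC[C@]2(C)C1=COC(=O)c1cc3c(cc12)C(=O)C=C(S(=O)(=O)CCN)C3=O
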